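**Retrosynthetic overview**

1. Target 12 ⇐ tetra-O-benzyl flavone 11 by hydrogenolysis of all four benzyl ethers.
2. 11 ⇐ chromone 8 + 1-(benzyloxy)-4-iodobenzene 9, disconnecting the bond from pyranone C2 to C1′ of ring B. Both carbons are acceptor carbons, so the union rests on polarity reversal at C2 (C–H zincation, then Negishi coupling).
3. Enabling feature: the C2–H of the γ-pyrone ring C. C2 is bound to the ring oxygen O1 and is the β-carbon of the vinylogous ester O1–C2=C3–C4=O, which makes this the most acidic C–H of 8.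
4. 8 ⇐ 8-iodochromone 5 + benzylzinc reagent 7 (C8–CH2, Negishi); 5 ⇐ iodinated o-hydroxyacetophenone 3 + one carbon (ring C closed through O1–C2); 3 ⇐ phloroacetophenone 1.
5. Ring order: ring A, ring B and the benzyl ring are bought; ring C is the only ring made (step 3), before both cross-couplings.

Key step: step 6

Remark on the chemistry: the target has no stereocentre, stereoaxis or configured double bond. It is achiral, so the compound as drawn is the only stereoisomer and no stereocontrol is needed. Compounds 1, 6, 9 and the base TMPZnCl·LiCl (THF solution) are taken as commercial.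

**Route**

Step 1
Reactants: 1 2,4,6-trihydroxyacetophenone
Product: 2 1-[2,4-bis(benzyloxy)-6-hydroxyphenyl]ethan-1-one
Conditions: BnBr (2.1 equiv), K2CO3 (2.2 equiv), DMF, 0 → 25 °C
Reagents that add atoms: benzyl bromide, BrCc1ccccc1
Why: Williamson ether synthesis in which the para hydroxyl and one ortho hydroxyl are alkylated, while the last ortho hydroxyl, locked in a hydrogen bond to the acetyl C=O, should stay free; the two ortho hydroxyls of 1 are equivalent, so only one dibenzyl ether can form.

Step 2
Reactants: 2 1-[2,4-bis(benzyloxy)-6-hydroxyphenyl]ethan-1-one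
Product: 3 1-[4,6-bis(benzyloxy)-2-hydroxy-3-iodophenyl]ethan-1-one
Conditions: NIS (1.05 equiv), TFA (10 mol %), MeCN, 0 → 25 °C, dark
Reagents that add atoms: N-iodosuccinimide, O=C1CCC(=O)N1I
Why: Electrophilic aromatic iodination, expected at C3 because this position is ortho to the free hydroxyl and less hindered than C5 between the two benzyloxy groups, as is usual for halogenation of 2-hydroxy-4,6-dialkoxyacetophenones.

Step 3
Reactants: 3 1-[4,6-bis(benzyloxy)-2-hydroxy-3-iodophenyl]ethan-1-one
Product: 5 5,7-bis(benzyloxy)-8-iodo-4H-chromen-4-one, via (E)-enaminone 4 (not isolated)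
Conditions: Me2NCH(OMe)2 (3 equiv), PhMe, 100 °C; evaporate; then conc. aq. HCl, CH2Cl2, 25 °C
Reagents that add atoms: N,N-dimethylformamide dimethyl acetal, COC(OC)N(C)C
Why: Enaminone route to 3-unsubstituted chromones, in which condensation at the acetyl CH3 is followed by acid-promoted intramolecular oxa-Michael addition and loss of dimethylamine (6-endo closure of ring C through the only free phenol), so that the iodinated carbon becomes C8.

Step 4
Reactants: 6 1-(benzyloxy)-4-(chloromethyl)benzene
Product: 7 [4-(benzyloxy)benzyl]zinc chloride, kept as a titrated THF solution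
Conditions: Zn dust (1.5 equiv, activated with BrCH2CH2Br and TMSCl), LiCl (1.5 equiv), THF, 25 °C
Reagents that add atoms: zinc, [Zn]
Why: Direct oxidative insertion of LiCl-activated zinc into the benzylic C–Cl bond, a standard preparation of benzylic zinc chlorides that leaves the aryl benzyl ether untouched and keeps Wurtz homocoupling slow at 25 °C.

Step 5
Reactants: 5 5,7-bis(benzyloxy)-8-iodo-4H-chromen-4-one; 7 [4-(benzyloxy)benzyl]zinc chloride
Product: 8 5,7-bis(benzyloxy)-8-[4-(benzyloxy)benzyl]-4H-chromen-4-one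
Conditions: 7 (1.3 equiv), Pd(OAc)2 (2 mol %), SPhos (4 mol %), THF, 25 → 50 °C
Reagents that add atoms: none
Why: Negishi sp2–sp3 cross-coupling, in which the bulky electron-rich phosphine allows oxidative addition at the hindered C8–I bond and the benzylzinc reagent transmetalates without adding to the pyranone enone or carbonyl.

Step 6
Reactants: 8 5,7-bis(benzyloxy)-8-[4-(benzyloxy)benzyl]-4H-chromen-4-one; 9 1-(benzyloxy)-4-iodobenzene
Product: 11 5,7-bis(benzyloxy)-8-[4-(benzyloxy)benzyl]-2-[4-(benzyloxy)phenyl]-4H-chromen-4-one, via 2-chromonylzinc chloride 10 (not isolated)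
Conditions: TMPZnCl·LiCl (1.3 equiv), THF, 25 °C; then 9 (1.2 equiv), Pd(dba)2 (3 mol %), P(2-furyl)3 (6 mol %), THF, 50 °C
Reagents that add atoms: none
Why: The hindered, non-nucleophilic zinc amide removes the C2–H of the γ-pyrone ring, the most acidic C–H of 8 because C2 is bound to O1 and is the β-carbon of the vinylogous ester O1–C2=C3–C4=O, and gives the 2-chromonylzinc chloride 10, in which the normally electrophilic C2 has become a carbon nucleophile. Pd(0) then inserts into the C–I bond of 9, the zinc reagent transmetalates and reductive elimination forms the C2–C1′ bond, so that two acceptor carbons are joined and the complete protected flavone skeleton appears in one operation. The closest known reaction type is the regioselective C2-zincation of chromones with TMP-zinc amides followed by Negishi arylation to flavones. No ring is closed and no stereocentre is formed, the product being planar and achiral. The step needs site selectivity for C2 over C3, C6 and the diarylmethane CH2: magnesium- or boron-centred Lewis acids, which would bind C4=O and steer the base to C3, are left out, and the aromatic C6–H and the benzylic CH2 groups are too weakly acidic for a zinc amide. The benzyl ethers carry no acidic proton, and the covalent C–Zn bond should neither open the pyrone ring nor attack C4=O.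

Step 7
Reactants: 11 5,7-bis(benzyloxy)-8-[4-(benzyloxy)benzyl]-2-[4-(benzyloxy)phenyl]-4H-chromen-4-one
Product: 12 5,7-dihydroxy-8-(4-hydroxybenzyl)-2-(4-hydroxyphenyl)-4H-chromen-4-one
Conditions: H2 (1 atm), 10% Pd/C, THF–MeOH (1:1), 25 °C
Reagents that add atoms: none
Why: Catalytic hydrogenolysis of the four aryl benzyl ethers under neutral conditions, which should leave the conjugated C2=C3 bond and the diarylmethane C–C bond intact and avoids the acid-induced loss or migration of the C8 benzyl group.

**Compound list**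

1 | 2,4,6-trihydroxyacetophenone | CC(=O)c1c(O)cc(O)cc1O | starting material
2 | 1-[2,4-bis(benzyloxy)-6-hydroxyphenyl]ethan-1-one | CC(=O)c1c(O)cc(OCc2ccccc2)cc1OCc1ccccc1 | intermediate
3 | 1-[4,6-bis(benzyloxy)-2-hydroxy-3-iodophenyl]ethan-1-one | CC(=O)c1c(O)c(I)c(OCc2ccccc2)cc1OCc1ccccc1 | intermediate
4 | (E)-1-[4,6-bis(benzyloxy)-2-hydroxy-3-iodophenyl]-3-(dimethylamino)prop-2-en-1-one | CN(C)/C=C/C(=O)c1c(O)c(I)c(OCc2ccccc2)cc1OCc1ccccc1 | intermediate
5 | 5,7-bis(benzyloxy)-8-iodo-4H-chromen-4-one | O=c1ccoc2c(I)c(OCc3ccccc3)cc(OCc3ccccc3)c12 | intermediate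
6 | 1-(benzyloxy)-4-(chloromethyl)benzene | ClCc1ccc(OCc2ccccc2)cc1 | starting material
7 | [4-(benzyloxy)benzyl]zinc chloride | Cl[Zn]Cc1ccc(OCc2ccccc2)cc1 | intermediate
8 | 5,7-bis(benzyloxy)-8-[4-(benzyloxy)benzyl]-4H-chromen-4-one | O=c1ccoc2c(Cc3ccc(OCc4ccccc4)cc3)c(OCc3ccccc3)cc(OCc3ccccc3)c12 | intermediate
9 | 1-(benzyloxy)-4-iodobenzene | Ic1ccc(OCc2ccccc2)cc1 | starting material
10 | {5,7-bis(benzyloxy)-8-[4-(benzyloxy)benzyl]-4-oxo-4H-chromen-2-yl}zinc chloride | O=c1cc([Zn]Cl)oc2c(Cc3ccc(OCc4ccccc4)cc3)c(OCc3ccccc3)cc(OCc3ccccc3)c12 | intermediate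
11 | 5,7-bis(benzyloxy)-8-[4-(benzyloxy)benzyl]-2-[4-(benzyloxy)phenyl]-4H-chromen-4-one | O=c1cc(-c2ccc(OCc3ccccc3)cc2)oc2c(Cc3ccc(OCc4ccccc4)cc3)c(OCc3ccccc3)cc(OCc3ccccc3)c12 | intermediate
12 | 5,7-dihydroxy-8-(4-hydroxybenzyl)-2-(4-hydroxyphenyl)-4H-chromen-4-one | O=c1cc(-c2ccc(O)cc2)oc2c(Cc3ccc(O)cc3)c(O)cc(O)c12 | target

**Totals and risks**

Total step count: 7. Longest linear sequence: 6 steps (steps 1, 2, 3, 5, 6, 7); step 4 is a one-step side branch.

Step 6 (key step). The metalation may be incomplete or may drift to C3 if the carbonyl oxygen becomes complexed. Transmetalation of the electron-rich chromonylzinc species may also be slow, so that it is simply protonated back to 8 on work-up. The fallback sets out from 8 and treats C2 as the electrophile it naturally is. Palladium(II)-catalysed conjugate addition of 4-(benzyloxy)phenylboronic acid (Pd(TFA)2, 2,2′-bipyridine, aqueous AcOH–THF, 60 °C) should give the racemic flavanone 5,7-bis(benzyloxy)-8-[4-(benzyloxy)benzyl]-2-[4-(benzyloxy)phenyl]chroman-4-one F1. Aerobic palladium(II) α,β-dehydrogenation (Pd(TFA)2, DMSO, O2, 80 °C) then removes the transient C2 stereocentre and comes back to the route at 11.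

Step 2. Iodination may take place at the position between the two benzyloxy groups or go on to the di-iodide, which would place the benzyl group at C6 of the chromone. The fallback sets out from 2 and uses a bond formation that can only occur ortho to the free phenol.
- Magnesium-mediated ortho-formylation (MgCl2, Et3N, paraformaldehyde, MeCN, reflux) should give 3-acetyl-4,6-bis(benzyloxy)-2-hydroxybenzaldehyde F2.
- Aldehyde-selective rhodium(I)-catalysed 1,2-addition of 4-(benzyloxy)phenylboronic acid should give the racemic carbinol 1-{4,6-bis(benzyloxy)-3-[(4-(benzyloxy)phenyl)(hydroxy)methyl]-2-hydroxyphenyl}ethan-1-one F3.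
- Ionic hydrogenation (Et3SiH, TFA, CH2Cl2, −20 °C), in which the doubly benzylic carbinol ionises far faster than the chelated ketone is reduced, should give 1-{4,6-bis(benzyloxy)-3-[4-(benzyloxy)benzyl]-2-hydroxyphenyl}ethan-1-one F4.
- The conditions of step 3 should then lead through the enaminone (E)-1-{4,6-bis(benzyloxy)-3-[4-(benzyloxy)benzyl]-2-hydroxyphenyl}-3-(dimethylamino)prop-2-en-1-one F5 and come back to the route at 8, with steps 3 to 5 no longer needed.

Step 5. Oxidative addition and transmetalation at the di-ortho-substituted C8–I bond may be slow, so that homocoupling of the benzylzinc reagent and protodeiodination outrun the cross-coupling. The fallback sets out from 5 and exchanges the roles of the partners. Miyaura borylation (B2pin2, PdCl2(dppf), KOAc, dioxane, 90 °C) should give 5,7-bis(benzyloxy)-8-(4,4,5,5-tetramethyl-1,3,2-dioxaborolan-2-yl)-4H-chromen-4-one F6. Suzuki–Miyaura coupling of F6 with the benzylic chloride 6 (Pd(PPh3)4, anhydrous K3PO4, toluene, 80 °C, water excluded to protect the base-sensitive pyrone) then comes back to the route at 8, and step 4 is not needed.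

**Further compounds**

F1 | step 6 | 5,7-bis(benzyloxy)-8-[4-(benzyloxy)benzyl]-2-[4-(benzyloxy)phenyl]chroman-4-one (racemic) | O=C1CC(c2ccc(OCc3ccccc3)cc2)Oc2c(Cc3ccc(OCc4ccccc4)cc3)c(OCc3ccccc3)cc(OCc3ccccc3)c21
F2 | step 2 | 3-acetyl-4,6-bis(benzyloxy)-2-hydroxybenzaldehyde | CC(=O)c1c(O)c(C=O)c(OCc2ccccc2)cc1OCc1ccccc1
F3 | step 2 | 1-{4,6-bis(benzyloxy)-3-[(4-(benzyloxy)phenyl)(hydroxy)methyl]-2-hydroxyphenyl}ethan-1-one (racemic) | CC(=O)c1c(O)c(C(O)c2ccc(OCc3ccccc3)cc2)c(OCc2ccccc2)cc1OCc1ccccc1
F4 | step 2 | 1-{4,6-bis(benzyloxy)-3-[4-(benzyloxy)benzyl]-2-hydroxyphenyl}ethan-1-one | CC(=O)c1c(O)c(Cc2ccc(OCc3ccccc3)cc2)c(OCc2ccccc2)cc1OCc1ccccc1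
F5 | step 2 | (E)-1-{4,6-bis(benzyloxy)-3-[4-(benzyloxy)benzyl]-2-hydroxyphenyl}-3-(dimethylamino)prop-2-en-1-one | CN(C)/C=C/C(=O)c1c(O)c(Cc2ccc(OCc3ccccc3)cc2)c(OCc2ccccc2)cc1OCc1ccccc1
F6 | step 5 | 5,7-bis(benzyloxy)-8-(4,4,5,5-tetramethyl-1,3,2-dioxaborolan-2-yl)-4H-chromen-4-one | O=c1ccoc2c(B3OC(C)(C)C(C)(C)O3)c(OCc3ccccc3)cc(OCc3ccccc3)c12
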